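The route rests on cutting the side chain (C1''–C8'', counted from ring A) between the vinylic carbon C2'' and the methyl-bearing methine C3''. The key step exploits this sp2–sp3 junction: a trans-styrenyl unit on ring-A carbon C6 beside an unactivated secondary stereocentre. A stereoretentive Negishi coupling unites a configurationally stable secondary alkylzinc, made from (R)-sulcatol, with the (E)-2-iodovinyl group of tris-silylated (2S)-naringenin. In one operation the whole C8 chain joins the intact flavanone, the E alkene is kept and C3'' arrives as S, while the C4 ketone and the chiral-pool C2 centre stay untouched.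

Key step: step 7

Assumption: (2S)-naringenin and (R)-sulcatol are bought as single enantiomers of checked optical purity; B-ring atoms carry one prime, side-chain atoms two primes.

Step 1
Reactants: 1 (2S)-naringenin
Product: 2 (2S)-7,4'-bis-O-(tert-butyldimethylsilyl)naringenin (5-OH free)
Conditions: TBSCl (2.2 equiv), imidazole (4 equiv), DMF, 0 °C to rt
Reagents that add atoms: tert-butyldimethylsilyl chloride, CC(C)(C)[Si](C)(C)Cl
Why: Phenol silylation; the 7-OH and 4'-OH should react while the 5-OH, hydrogen-bonded to the C4 carbonyl, stays free, and the weak base imidazole should not open the pyranone, so C2 is kept.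

Step 2
Reactants: 2 (2S)-7,4'-bis-O-TBS-naringenin
Product: 3 (2S)-6-iodo-7,4'-bis-O-TBS-naringenin
Conditions: NIS (1.05 equiv), DMF, 0 °C to rt, dark
Reagents that add atoms: N-iodosuccinimide, O=C1CCC(=O)N1I
Why: Electrophilic aromatic iodination; in 5-hydroxy-7-alkoxyflavonoids the free chelated 5-OH is expected to steer NIS to its ortho carbon C6, and one equivalent at low temperature should avoid a second iodination at C8.

Step 3
Reactants: 3 (2S)-6-iodo-7,4'-bis-O-TBS-naringenin; 4 (E)-1,2-bis(tributylstannyl)ethene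
Product: 5 (2S)-6-[(E)-2-(tributylstannyl)ethenyl]-7,4'-bis-O-TBS-naringenin
Conditions: Pd(PPh3)4 (5 mol%), toluene, 90 °C; 4 in threefold excess; chromatography on base-washed silica
Reagents that add atoms: none
Why: Stille coupling; one alkenyl group of the distannane, used in excess to suppress the second coupling, is transferred to the aryl iodide with retention of the E geometry under base-free conditions that leave C2 untouched.

Step 4
Reactants: 5 (2S)-6-[(E)-2-(tributylstannyl)ethenyl]-7,4'-bis-O-TBS-naringenin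
Product: 6 (2S)-6-[(E)-2-iodoethenyl]-7,4'-bis-O-TBS-naringenin
Conditions: I2 (1.05 equiv), CH2Cl2, 0 °C, dark; aq. Na2S2O3/KF work-up
Reagents that add atoms: iodine, II
Why: Iododestannylation; ipso attack of iodine at the tin-bearing carbon is much faster than iodination of the arene and proceeds with retention, giving the E-alkenyl iodide.

Step 5
Reactants: 6 (2S)-6-[(E)-2-iodoethenyl]-7,4'-bis-O-TBS-naringenin
Product: 7 (2S)-6-[(E)-2-iodoethenyl]-5,7,4'-tris-O-TBS-naringenin
Conditions: TBSOTf (1.5 equiv), 2,6-lutidine (3 equiv), CH2Cl2, –78 to 0 °C; filtration through neutral alumina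
Reagents that add atoms: tert-butyldimethylsilyl triflate, CC(C)(C)[Si](C)(C)OS(=O)(=O)C(F)(F)F
Why: Silylation with the strong silyl donor TBSOTf and a hindered weak base should cap the chelated 5-OH, removing the only acidic proton before the organozinc step.

Step 6
Reactants: 8 (R)-6-methylhept-5-en-2-ol ((R)-sulcatol)
Product: 9 (S)-6-iodo-2-methylhept-2-ene
Conditions: PPh3 (1.2 equiv), I2 (1.2 equiv), N-methylimidazole (1.2 equiv), CH2Cl2, –10 °C
Reagents that add atoms: iodine, II
Why: Appel iodination; iodide displaces the alkoxyphosphonium group in an SN2 step with inversion, so the (R)-alcohol should give the (S)-iodide, and the low temperature limits racemisation by iodide exchange.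

Step 7
Reactants: 9 (S)-6-iodo-2-methylhept-2-ene (1.8 equiv); 7 (2S)-6-[(E)-2-iodoethenyl]-5,7,4'-tris-O-TBS-naringenin
Product: 12 5,7,4'-tris-O-TBS ether of the target, via (S)-6-methylhept-5-en-2-yllithium 10 (not isolated), via (S)-sec-alkyl(trimethylsilylmethyl)zinc 11 (not isolated)
Conditions: 9 added to t-BuLi (2.2 equiv per 9), pentane/Et2O 3:2, –100 °C, 1 min; Me3SiCH2ZnBr·LiBr (1.1 equiv per 9), THF, –100 to –30 °C; then 7, Pd-PEPPSI-IPent (4 mol%), –25 °C to rt
Reagents that add atoms: tert-butyllithium, [Li]C(C)(C)C (gives the lithium of 10); (trimethylsilyl)methylzinc bromide, C[Si](C)(C)C[Zn]Br (gives the zinc and the silylmethyl group of 11)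
Why: Iodine–lithium exchange at –100 °C should proceed through an iodine ate complex with retention to give 10, which is trapped at once by the zinc bromide with retention to give 11, a secondary alkylzinc expected to hold its configuration for the hours needed. Palladium(0) inserts into the alkenyl C–I bond of 7 with retention of the E geometry, the secondary alkyl group (not the silylmethyl dummy ligand) is transferred from zinc with retention, and reductive elimination forms the C2''–C3'' bond; the closest known reaction type is the stereoretentive Negishi coupling of chiral non-stabilised secondary alkylzinc reagents with alkenyl iodides. No ring is closed. C3'' is not created but transferred: its S configuration is controlled by the configuration of 9 through three retentive events, and the alkene geometry by that of the iodide. The step needs chemoselectivity for the C–I bond over the C4 ketone, secured because all organolithium is converted into organozinc before 7 is added, and branched-over-linear fidelity, secured by the bulky NHC ligand that makes reductive elimination faster than β-hydride elimination.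

Step 8
Reactants: 12 5,7,4'-tris-O-TBS ether of the target
Product: 13 (2S)-6-[(1E,3S)-3,7-dimethylocta-1,6-dien-1-yl]-5,7-dihydroxy-2-(4-hydroxyphenyl)chroman-4-one (CNP0150993.1)
Conditions: HF·pyridine, pyridine, THF, 0 °C to rt
Reagents that add atoms: none
Why: Fluoride cleavage of the three aryl silyl ethers under buffered, mildly acidic conditions should free the phenols without forming a phenoxide, so the pyranone does not open, C2 does not epimerise and neither alkene is touched.

Compound list
1 | (2S)-naringenin | Oc1cc2c(c(O)c1)C(=O)C[C@@H](c1ccc(O)cc1)O2 | starting material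
2 | (2S)-7-(tert-butyldimethylsilyloxy)-2-[4-(tert-butyldimethylsilyloxy)phenyl]-5-hydroxychroman-4-one | c1c(O[Si](C)(C)C(C)(C)C)cc2c(c1O)C(=O)C[C@@H](c1ccc(O[Si](C)(C)C(C)(C)C)cc1)O2 | intermediate
3 | (2S)-7-(tert-butyldimethylsilyloxy)-2-[4-(tert-butyldimethylsilyloxy)phenyl]-5-hydroxy-6-iodochroman-4-one | Ic1c(O[Si](C)(C)C(C)(C)C)cc2c(c1O)C(=O)C[C@@H](c1ccc(O[Si](C)(C)C(C)(C)C)cc1)O2 | intermediate
4 | (E)-1,2-bis(tributylstannyl)ethene | CCCC[Sn](CCCC)(CCCC)/C=C/[Sn](CCCC)(CCCC)CCCC | starting material
5 | (2S)-7-(tert-butyldimethylsilyloxy)-2-[4-(tert-butyldimethylsilyloxy)phenyl]-5-hydroxy-6-[(E)-2-(tributylstannyl)ethenyl]chroman-4-one | CCCC[Sn](CCCC)(CCCC)/C=C/c1c(O[Si](C)(C)C(C)(C)C)cc2c(c1O)C(=O)C[C@@H](c1ccc(O[Si](C)(C)C(C)(C)C)cc1)O2 | intermediate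
6 | (2S)-7-(tert-butyldimethylsilyloxy)-2-[4-(tert-butyldimethylsilyloxy)phenyl]-5-hydroxy-6-[(E)-2-iodoethenyl]chroman-4-one | I/C=C/c1c(O[Si](C)(C)C(C)(C)C)cc2c(c1O)C(=O)C[C@@H](c1ccc(O[Si](C)(C)C(C)(C)C)cc1)O2 | intermediate
7 | (2S)-5,7-bis(tert-butyldimethylsilyloxy)-2-[4-(tert-butyldimethylsilyloxy)phenyl]-6-[(E)-2-iodoethenyl]chroman-4-one | I/C=C/c1c(O[Si](C)(C)C(C)(C)C)cc2c(c1O[Si](C)(C)C(C)(C)C)C(=O)C[C@@H](c1ccc(O[Si](C)(C)C(C)(C)C)cc1)O2 | intermediate
8 | (R)-6-methylhept-5-en-2-ol ((R)-sulcatol) | CC(C)=CCC[C@@H](C)O | starting material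
9 | (S)-6-iodo-2-methylhept-2-ene | CC(C)=CCC[C@H](C)I | intermediate
10 | (S)-6-methylhept-5-en-2-yllithium | CC(C)=CCC[C@H](C)[Li] | intermediate
11 | (S)-(6-methylhept-5-en-2-yl)[(trimethylsilyl)methyl]zinc | CC(C)=CCC[C@H](C)[Zn]C[Si](C)(C)C | intermediate
12 | (2S)-5,7-bis(tert-butyldimethylsilyloxy)-2-[4-(tert-butyldimethylsilyloxy)phenyl]-6-[(1E,3S)-3,7-dimethylocta-1,6-dien-1-yl]chroman-4-one | CC(C)=CCC[C@H](C)/C=C/c1c(O[Si](C)(C)C(C)(C)C)cc2c(c1O[Si](C)(C)C(C)(C)C)C(=O)C[C@@H](c1ccc(O[Si](C)(C)C(C)(C)C)cc1)O2 | intermediate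
13 | (2S)-6-[(1E,3S)-3,7-dimethylocta-1,6-dien-1-yl]-5,7-dihydroxy-2-(4-hydroxyphenyl)chroman-4-one (CNP0150993.1) | CC(C)=CCC[C@H](C)/C=C/c1c(O)cc2c(c1O)C(=O)C[C@@H](c1ccc(O)cc1)O2 | target

Total step count: 8
Longest linear sequence: 7 steps (steps 1–5, 7 and 8, from naringenin); step 6 prepares the second fragment.

Steps most likely to fail

Step 7. Partial loss of configuration at the carbanionic carbon during the iodine–lithium exchange, or β-hydride elimination and re-insertion on palladium, would give the C3'' epimer or the straight-chain isomer, which would be hard to separate from the product. The fallback makes the same bond by a boron 1,2-metallate rearrangement with the ketone masked. Setting out from 7, Luche reduction (NaBH4, CeCl3, THF/MeOH, –20 °C) should give mainly the cis (2S,4S)-5,7-bis(tert-butyldimethylsilyloxy)-2-[4-(tert-butyldimethylsilyloxy)phenyl]-6-[(E)-2-iodoethenyl]chroman-4-ol F1; its C4 configuration is of no consequence. Separately, commercial 5-bromo-2-methylpent-2-ene is converted (Mg, THF; then isopropoxy pinacolborane) into 4,4,5,5-tetramethyl-2-(4-methylpent-3-en-1-yl)-1,3,2-dioxaborolane F2. Lithiation–borylation of F2 with ethyl N,N-diisopropylcarbamate (s-BuLi, (+)-sparteine, Et2O, –78 °C, then warming) should give (S)-4,4,5,5-tetramethyl-2-(6-methylhept-5-en-2-yl)-1,3,2-dioxaborolane F3. F1 is treated with t-BuLi (3 equiv, THF, –78 °C; the first equivalent forms the C4 alkoxide) and the alkenyllithium is captured by F3. The ate complex is exposed to PhSeCl and then mCPBA (1 equiv, –45 °C), the selenium-mediated syn-elimination variant of the Zweifel olefination. Anti selenation/1,2-migration followed by syn elimination should give the E alkene with retention at the migrating carbon, the (2S,4S)-5,7-bis(tert-butyldimethylsilyloxy)-2-[4-(tert-butyldimethylsilyloxy)phenyl]-6-[(1E,3S)-3,7-dimethylocta-1,6-dien-1-yl]chroman-4-ol F4. Dess–Martin oxidation of F4 comes back to the route at 12.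

Step 3. A second coupling of the product stannane with the aryl iodide, slow oxidative addition at the hindered electron-rich C6–I bond, and protodestannylation during purification may erode the step. The fallback sets out from 3 with a Negishi coupling using (E)-2-(trimethylsilyl)vinylzinc chloride (from (E)-(2-bromovinyl)trimethylsilane, t-BuLi, ZnCl2; 2.5 equiv; Pd(OAc)2/SPhos, THF, 40 °C). This should give the robust (2S)-7-(tert-butyldimethylsilyloxy)-2-[4-(tert-butyldimethylsilyloxy)phenyl]-5-hydroxy-6-[(E)-2-(trimethylsilyl)ethenyl]chroman-4-one F5. Silylation of the 5-OH (TBSOTf, 2,6-lutidine) gives (2S)-5,7-bis(tert-butyldimethylsilyloxy)-2-[4-(tert-butyldimethylsilyloxy)phenyl]-6-[(E)-2-(trimethylsilyl)ethenyl]chroman-4-one F6. Ipso-iododesilylation of F6 (NIS, MeCN, 0 °C) comes back to the route at 7.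

Step 2. Attack of the iodonium at C8 (para to the 5-OH) or double iodination would spoil the regiochemistry. The fallback sets out from 2 with an ortho-specific formylation of the free phenol through its magnesium phenoxide (MgCl2, Et3N, paraformaldehyde, MeCN, reflux). This should give (2S)-7-(tert-butyldimethylsilyloxy)-2-[4-(tert-butyldimethylsilyloxy)phenyl]-5-hydroxy-4-oxochroman-6-carbaldehyde F7. Takai iodo-olefination of F7 (CrCl2, CHI3, THF, 0 °C) comes back to the route at 6 and bypasses steps 3 and 4.

Further compounds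
F1 | step 7 | (2S,4S)-5,7-bis(tert-butyldimethylsilyloxy)-2-[4-(tert-butyldimethylsilyloxy)phenyl]-6-[(E)-2-iodoethenyl]chroman-4-ol | I/C=C/c1c(O[Si](C)(C)C(C)(C)C)cc2c(c1O[Si](C)(C)C(C)(C)C)[C@@H](O)C[C@@H](c1ccc(O[Si](C)(C)C(C)(C)C)cc1)O2
F2 | step 7 | 4,4,5,5-tetramethyl-2-(4-methylpent-3-en-1-yl)-1,3,2-dioxaborolane | CC(C)=CCCB1OC(C)(C)C(C)(C)O1
F3 | step 7 | (S)-4,4,5,5-tetramethyl-2-(6-methylhept-5-en-2-yl)-1,3,2-dioxaborolane | CC(C)=CCC[C@H](C)B1OC(C)(C)C(C)(C)O1
F4 | step 7 | (2S,4S)-5,7-bis(tert-butyldimethylsilyloxy)-2-[4-(tert-butyldimethylsilyloxy)phenyl]-6-[(1E,3S)-3,7-dimethylocta-1,6-dien-1-yl]chroman-4-ol | CC(C)=CCC[C@H](C)/C=C/c1c(O[Si](C)(C)C(C)(C)C)cc2c(c1O[Si](C)(C)C(C)(C)C)[C@@H](O)C[C@@H](c1ccc(O[Si](C)(C)C(C)(C)C)cc1)O2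
F5 | step 3 | (2S)-7-(tert-butyldimethylsilyloxy)-2-[4-(tert-butyldimethylsilyloxy)phenyl]-5-hydroxy-6-[(E)-2-(trimethylsilyl)ethenyl]chroman-4-one | C[Si](C)(C)/C=C/c1c(O[Si](C)(C)C(C)(C)C)cc2c(c1O)C(=O)C[C@@H](c1ccc(O[Si](C)(C)C(C)(C)C)cc1)O2
F6 | step 3 | (2S)-5,7-bis(tert-butyldimethylsilyloxy)-2-[4-(tert-butyldimethylsilyloxy)phenyl]-6-[(E)-2-(trimethylsilyl)ethenyl]chroman-4-one | C[Si](C)(C)/C=C/c1c(O[Si](C)(C)C(C)(C)C)cc2c(c1O[Si](C)(C)C(C)(C)C)C(=O)C[C@@H](c1ccc(O[Si](C)(C)C(C)(C)C)cc1)O2
F7 | step 2 | (2S)-7-(tert-butyldimethylsilyloxy)-2-[4-(tert-butyldimethylsilyloxy)phenyl]-5-hydroxy-4-oxochroman-6-carbaldehyde | O=Cc1c(O[Si](C)(C)C(C)(C)C)cc2c(c1O)C(=O)C[C@@H](c1ccc(O[Si](C)(C)C(C)(C)C)cc1)O2
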